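I decide to follow one number through these flasks, the drain count, and to let the other concentrations wait.

    starting material + partner ⇌ intermediate (K1 = 10 M⁻¹, k1 = 0.092 M⁻¹ min⁻¹, Ea1 = 96.0 kJ mol⁻¹, ΔH1 = −67.0 kJ mol⁻¹)
    intermediate ⇌ target + by-product (K2 = 2.4 M, k2 = 0.0028 min⁻¹, Ea2 = 116 kJ mol⁻¹, ΔH2 = −47.0 kJ mol⁻¹)
    gas ⇌ partner, rate k3*(csat - [partner]) (k3 = 0.031 min⁻¹, csat = 200 mM)
    solid substrate ⇌ starting material, rate k4*(cs4 - [starting material]) while solid is left; crystals form when [starting material] > cs4 (cs4 = 0.90 M, k4 = 0.023 min⁻¹)
    (constants at 110 °C)

all flasks: solid substrate 1.0 M; gas 200 mM (held); time 10 h

| flask | temperature |
|---|---|
| grey | 125 °C |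
| violet | 140 °C |
| red | 110 °C |
| green | 95 °C |

- as a solid, counted per litre of solution: solid substrate
- at the start none of partner is dissolved
- all constants are for 110 °C and move with temperature by the activation energies and enthalpies
- at the start none of the solid substrate is in solution
- what has only dissolved of solid substrate counts as not reacted

* the flask that comes out highest in amount of intermediate, in percent of the solid substrate charged, or "all alike" when all lie within 1.5 percentage points (grey / violet / red / green / all alike)
* intermediate at the end, in percent of the solid substrate charged, grey
* intermediate at the end, in percent of the solid substrate charged, violet
* intermediate at the end, in percent of the solid substrate charged, red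
* intermediate at the end, in percent of the solid substrate charged, green

Red at 110 °C and green at 95 °C look nearly the same, with the same charge and the same gas, so I compare those two. I count the whole charge as a pool of starting material plus intermediate, and I hold c(partner) at 200 mM, which makes the first step pseudo-first-order. In green the first step has a rate constant of 0.0269 M⁻¹ min⁻¹ and, with c(partner) so held, relaxes at 0.00653 min⁻¹. The pool drains far more slowly, at 5.24 × 10⁻⁴ min⁻¹, so I let the first step stand at equilibrium inside the pool. The ratio c(intermediate)/c(starting material) is then K1 c(partner), 4.71 in green, and the drain above is k2 times the share of the pool held as intermediate.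

Over 10 h that gives 0.314 for green. This number, the drain rate of the pool times the time, is the drain count. The pool keeps exp(−count) of itself, so for green I reckon 60.2% intermediate and 27.0% target. The same reckoning for red has ratio 2.00 and count 1.12, which gives 21.8% intermediate and 67.4% target.

But the count leaves out the backward second step. The backward rate over the forward one is c(target) c(by-product)/(K2 c(intermediate)), which grows as target builds. At my end values it is 2.76% in green and 86.9% in red. So I take green as under kinetic control and commit to about 60.2%, while in red I expect the drain to slow on the way, and so more intermediate than 21.8%, though less than in green.

The forecast names green as highest, with 21.7% for grey, 18.5% for violet, 31% for red and 62% for green, saying of red and green that “the intermediate is still kinetically held up because its onward conversion is slow”.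

The flasks give 21.7% for grey, 18.5% for violet, 31.7% for red and 61.8% for green, so green is highest. In green at 10.0 h, intermediate is still made 1.06 times faster than it is used up, each step taken net, which my falling curve does not have. Green read at 25 h has a drain count of 0.786, which by my reckoning gives 37.6% intermediate, and that flask holds 44.3%.

The rate constants are made up, and the outcome is calculated.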